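The whole plan depends on cutting the C3–O bond of the C3–O–C7′ enol aryl ether. That cut releases two intact, unfunctionalised coumarins, esculetin 1 and umbelliferone 2. The key step is an anodic dehydrogenative cross-coupling (C3–H + H–O7′) modelled on the presumed biosynthesis. It exploits the catechol of ring A and its conjugation with the C3=C4 bond. In the 6,7-o-quinone the linear dienone O=C6–C5=C4a–C4=C3 makes C3 electrophilic, although it is normally the nucleophilic carbon of the pyranone ring. The phenoxide of 2 adds there and proton loss rearomatises ring A. One operation makes the whole bicoumarin skeleton without halogen, metal or protecting group. Acidity-guided 7-O-methylation finishes the target.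

Key step: step 1

Remark: the target has no stereocentre, stereogenic axis or open-chain double bond. It is achiral, so no enantiomer has to be chosen and no step has to control configuration.

Step 1
Reactants: 1 esculetin (6,7-dihydroxy-2H-chromen-2-one); 2 umbelliferone (7-hydroxy-2H-chromen-2-one)
Product: 5 6,7-dihydroxy-3-[(2-oxo-2H-chromen-7-yl)oxy]-2H-chromen-2-one, via esculetin o-quinone (2H-chromene-2,6,7-trione) 3 (not isolated), via p-quinone methide adduct 6-hydroxy-3-[(2-oxo-2H-chromen-7-yl)oxy]-3H-chromene-2,7-dione 4 (not isolated)
Conditions: graphite felt (+) | Pt (−), divided cell, 2.0 F/mol matched to a slow feed of 1, anode near +0.4 V vs Ag/AgCl (to be fixed by voltammetry in the cell); 2 (4 equiv); MeCN/0.1 M phosphate buffer pH 7.3 (1:2), Ar, 5 °C; then 1 h without current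
Reagents that add atoms: none
Why: Proposed new method: the anode, held at the first wave of 1, takes 2 e−/2 H+ from the catechol only and gives o-quinone 3, whose linear dienone O=C6–C5=C4a–C4=C3 ends at C3; the 7′-phenoxide of 2 adds there through oxygen (1,6-oxa-Michael addition) to give p-quinone methide 4, the intermediate expected from the 8–O–4′-type phenol coupling of the presumed biosynthesis, and loss of the acidic C3–H (α to C2=O) rearomatises ring A irreversibly to 5 while the protons are reduced to H2 at the cathode. The closest known reaction types are the anodic oxidation of catechols followed by Michael addition of a nucleophile (EC sequence), the copper/O2-mediated addition of phenols through oxygen to o-quinones, and the oxidative 8–O–4′ dehydrodimerisation of ferulates, which ends in the same α-aryloxycinnamate motif; none has been shown for C3 of a coumarin. No ring is closed and no lasting stereocentre is set: C3 of 4 is a transient racemic sp3 centre that becomes planar again in 5. Cross-selectivity is needed and is secured by the much lower oxidation potential of catechol 1 compared with monophenol 2, so that 1 can only become the electrophile and 2 only the nucleophile, and by the excess of 2 and the slow feed of 1, which keep unoxidised 1 from acting as the nucleophile. Site selectivity on 3 should favour C3 because the ordinary β-positions C4a and C8a are quaternary (addition there can only revert), C5 and C8 are reached only through the 1,6 ring channels that oxygen nucleophiles rarely use and that O1 weakens by donation into C8a=C8–C7=O, and between C3 and C4 the quinone carbonyl outweighs the lactone carbonyl as acceptor, just as 4-oxo-enoates are attacked α to the ester. O- over C-attack of 2 should follow from the kinetic preference of phenoxides for oxygen, from the deactivation of C6′ and C8′ by the pyranone acceptor, and from the fast aromatising proton loss that traps the kinetic adduct before it can revert.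

Step 2
Reactants: 5 6,7-dihydroxy-3-[(2-oxo-2H-chromen-7-yl)oxy]-2H-chromen-2-one
Product: 6 6-hydroxy-7-methoxy-3-[(2-oxo-2H-chromen-7-yl)oxy]-2H-chromen-2-one (target)
Conditions: MeI (1.1 equiv), NaHCO3 (1.2 equiv), DMF, Ar, 35 °C, sealed vessel
Reagents that add atoms: methyl iodide, CI
Why: Williamson O-methylation under acidity control: bicarbonate should ionise only the 7-OH, a vinylogous acid conjugated through C4a–C4=C3 with the lactone C2=O, as in the well-known 4-O-selective alkylation of 3,4-dihydroxybenzaldehyde, so the single equivalent of MeI should end on O7 and leave the 6-OH free; no stereocentre is involved.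

Compound list
1 | esculetin (6,7-dihydroxy-2H-chromen-2-one) | O=c1ccc2cc(O)c(O)cc2o1 | starting material
2 | umbelliferone (7-hydroxy-2H-chromen-2-one) | O=c1ccc2ccc(O)cc2o1 | starting material
3 | esculetin o-quinone (2H-chromene-2,6,7-trione) | O=C1C=CC2=CC(=O)C(=O)C=C2O1 | intermediate
4 | 6-hydroxy-3-[(2-oxo-2H-chromen-7-yl)oxy]-3H-chromene-2,7-dione (p-quinone methide adduct, racemic at C3, transient) | O=C1OC2=CC(=O)C(O)=CC2=CC1Oc1ccc2ccc(=O)oc2c1 | intermediate
5 | 6,7-dihydroxy-3-[(2-oxo-2H-chromen-7-yl)oxy]-2H-chromen-2-one | O=c1oc2cc(O)c(O)cc2cc1Oc1ccc2ccc(=O)oc2c1 | intermediate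
6 | 6-hydroxy-7-methoxy-3-[(2-oxo-2H-chromen-7-yl)oxy]-2H-chromen-2-one | COc1cc2oc(=O)c(Oc3ccc4ccc(=O)oc4c3)cc2cc1O | target

Total step count: 2
Longest linear sequence: 2

Steps most likely to fail (the route has only two steps, so only two can be ranked):

1. Step 1 (Proposed new method). Several processes may go wrong:
- The phenoxide may add at ring positions C5 or C8 of the oxidised ring A, or through carbon C8′/C6′ instead of oxygen.
- The catechol monomer may self-couple and oligomerise.
- Acyl attack or hydrolysis may occur at the lactone carbonyl, which behaves as a vinylogous anhydride in the oxidised state.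
- The coupled catechol may be oxidised further. This last process should be tolerable, because the charge is limited to 2 F/mol and redox exchange with unreacted 1 returns the material.

The fallback uses known chemistry and builds the pyranone of ring A around a preformed ether instead of coupling two coumarins. It sets out from 2 and comes back at 5. Williamson alkylation of 2 with ethyl bromoacetate (K2CO3, acetone, reflux) would give ethyl [(2-oxo-2H-chromen-7-yl)oxy]acetate F1. Saponification (LiOH, aq. THF, then HCl, which also recloses any opened lactone) would give [(2-oxo-2H-chromen-7-yl)oxy]acetic acid F2. Perkin condensation of F2 with commercial 2,4,5-trihydroxybenzaldehyde (O=Cc1cc(O)c(O)cc1O; Ac2O, Et3N, 120 °C) would form C3=C4 and O1–C2 and give 6,7-diacetoxy-3-[(2-oxo-2H-chromen-7-yl)oxy]-2H-chromen-2-one F3. Acid methanolysis (cat. HCl, MeOH, reflux, Ar) would then give 5.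

2. Step 2. Discrimination between O7 and O6 may be poor, a second methylation may occur, and the catechol may be oxidised by air in the basic medium.

The fallback replaces direct discrimination of two free phenols by stepwise unmasking. It sets out from 5 and comes back at 6. Silylation of both phenols (TBSCl, imidazole, DMF) would give 6,7-bis(tert-butyldimethylsilyloxy)-3-[(2-oxo-2H-chromen-7-yl)oxy]-2H-chromen-2-one F4. One equivalent of CsF with MeI (DMF, 0 °C) should cleave the silyl ether of the better leaving 7-phenoxide and methylate it in the same flask. Only one phenoxide can exist at a time, so double methylation is excluded, and any O-to-O silyl shift should rest on the side of the more stabilised 7-phenoxide. This would give 6-(tert-butyldimethylsilyloxy)-7-methoxy-3-[(2-oxo-2H-chromen-7-yl)oxy]-2H-chromen-2-one F5. Desilylation (TBAF/AcOH, THF, 0 °C) would give 6.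

Further compounds
F1 | step 1 | ethyl [(2-oxo-2H-chromen-7-yl)oxy]acetate | CCOC(=O)COc1ccc2ccc(=O)oc2c1
F2 | step 1 | [(2-oxo-2H-chromen-7-yl)oxy]acetic acid | OC(=O)COc1ccc2ccc(=O)oc2c1
F3 | step 1 | 6,7-diacetoxy-3-[(2-oxo-2H-chromen-7-yl)oxy]-2H-chromen-2-one | CC(=O)Oc1cc2oc(=O)c(Oc3ccc4ccc(=O)oc4c3)cc2cc1OC(C)=O
F4 | step 2 | 6,7-bis(tert-butyldimethylsilyloxy)-3-[(2-oxo-2H-chromen-7-yl)oxy]-2H-chromen-2-one | CC(C)(C)[Si](C)(C)Oc1cc2oc(=O)c(Oc3ccc4ccc(=O)oc4c3)cc2cc1O[Si](C)(C)C(C)(C)C
F5 | step 2 | 6-(tert-butyldimethylsilyloxy)-7-methoxy-3-[(2-oxo-2H-chromen-7-yl)oxy]-2H-chromen-2-one | COc1cc2oc(=O)c(Oc3ccc4ccc(=O)oc4c3)cc2cc1O[Si](C)(C)C(C)(C)C
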